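**Plan**

1. Numbering: benzofuran numbering (O1, C2, C3, C3a, C4–C7, C7a) for the core, ring A for its benzene ring, ring B for the 4-hydroxy-3-methoxyphenyl group, C9 for the CH2O carbon on C3.
2. Retrosynthetic cuts, in order: the enal C=C on C5 (Wittig) and the ester C–O; C7–OMe back to C7–SiMe3; then both bonds from ring A to the dihydrofuran, O1–C7a and C3–C3a, in one aryne annulation; the epoxy alcohol partner back to O-benzylvanillin.
3. Enabling feature: O1 (on C2) and C3 are 1,3-related and sit on the neighbouring ring A carbons C7a and C3a, and C3 carries C9–O. C3/C9–O is therefore an epoxide in disguise, so a 2,3-epoxy-1-alkoxide can deliver O1 as nucleophile and C3 as electrophile to the two carbons of an aryne.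
4. Forward order: ring A enters as a 3-silylaryne (SiMe3 at C7 steers the alkoxide and stands in for OMe); the dihydrofuran ring is closed in the key step; then Si → I → OMe, ester, phenol release and the enal chain last.
5. Stereochemistry: C2 and the epoxide carbon come from a Sharpless kinetic resolution (erythro epoxy alcohol); C3 is set by SN2 inversion in the ring closure, which maps erythro onto trans (2R,3S).

Key step: step 5

**Route**

Step 1
Reactants: 1 3,5-dibromo-4-hydroxybenzaldehyde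
Product: 2 2,6-dibromo-4-(5,5-dimethyl-1,3-dioxan-2-yl)phenol
Conditions: 2,2-dimethylpropane-1,3-diol, p-TsOH (cat.), toluene, reflux (Dean–Stark)
Reagents that add atoms: 2,2-dimethylpropane-1,3-diol, OCC(C)(C)CO
Why: Acid-catalysed acetalisation with azeotropic removal of water masks the aldehyde against the organolithium, alkoxide and fluoride steps that follow.

Step 2
Reactants: 2 2,6-dibromo-4-(5,5-dimethyl-1,3-dioxan-2-yl)phenol
Product: 7 4-(5,5-dimethyl-1,3-dioxan-2-yl)-2,6-bis(trimethylsilyl)phenyl trifluoromethanesulfonate, via aryl silyl ether 3 (not isolated), via bromo silyl phenolate 4 (not isolated), via bromo bis-silyl ether 5 (not isolated), via bis-silyl phenolate 6 (not isolated)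
Conditions: (Me3Si)2NH, THF, reflux, then evaporate; n-BuLi, THF, −78 °C to rt; Me3SiCl, −78 °C to rt; n-BuLi, −78 °C to rt; Tf2O, −78 to 0 °C
Reagents that add atoms: hexamethyldisilazane, C[Si](C)(C)N[Si](C)(C)C; chlorotrimethylsilane, C[Si](C)(C)Cl; trifluoromethanesulfonic anhydride, O=S(=O)(OS(=O)(=O)C(F)(F)F)C(F)(F)F
Why: Two rounds of retro-Brook rearrangement (Br/Li exchange, then 1,3 O→C silyl shift) followed by O-triflation of the hindered phenolate are the standard entry to 2-silylaryl triflates, and the acetal is inert to n-BuLi at low temperature.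

Step 3
Reactants: 8 4-(benzyloxy)-3-methoxybenzaldehyde
Product: 9 rac-1-[4-(benzyloxy)-3-methoxyphenyl]prop-2-en-1-ol
Conditions: CH2=CHMgBr, THF, 0 °C; then H2O
Reagents that add atoms: vinylmagnesium bromide, C=C[Mg]Br
Why: Grignard addition to the aryl aldehyde should give the racemic aryl vinyl carbinol.

Step 4
Reactants: 9 rac-1-[4-(benzyloxy)-3-methoxyphenyl]prop-2-en-1-ol
Product: 10 (S)-[4-(benzyloxy)-3-methoxyphenyl][(2R)-oxiran-2-yl]methanol
Conditions: Ti(OiPr)4 (0.2 equiv), L-(+)-diisopropyl tartrate (0.24 equiv), t-BuOOH (0.5 equiv), 4 Å MS, CH2Cl2, −20 °C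
Reagents that add atoms: tert-butyl hydroperoxide, CC(C)(C)OO
Why: Sharpless kinetic resolution: the titanium tartrate complex should epoxidise (R)-9 much faster than (S)-9, the tartrate setting the (2R)-oxirane carbon and the fast-reacting enantiomer giving the erythro relation to the carbinol centre, while (S)-9 is left behind and separated.

Step 5
Reactants: 10 (S)-[4-(benzyloxy)-3-methoxyphenyl][(2R)-oxiran-2-yl]methanol; 7 4-(5,5-dimethyl-1,3-dioxan-2-yl)-2,6-bis(trimethylsilyl)phenyl trifluoromethanesulfonate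
Product: 14 [(2R,3S)-2-[4-(benzyloxy)-3-methoxyphenyl]-5-(5,5-dimethyl-1,3-dioxan-2-yl)-7-(trimethylsilyl)-2,3-dihydro-1-benzofuran-3-yl]methanol, via potassium alkoxide 11 (not isolated), via aryne 12 (not isolated), via aryl anion 13 (not isolated)
Conditions: 10 (1.3 equiv), KH, THF, 0 °C; then 7, KF, 18-crown-6, THF, 0 °C to rt; then H2O
Reagents that add atoms: none
Why: Proposed new method: fluoride removes one SiMe3 group of 7 with loss of triflate to give aryne 12, the alkoxide oxygen of 11 adds to the aryne carbon that becomes C7a, and the aryl anion 13 formed at C3a opens the neighbouring epoxide at its CH carbon and releases the C9 alkoxide; the closest known reaction types are the nucleophile-addition/intramolecular-trapping annulations of arynes from 2-silylaryl triflates and the Parham-type cyclisation of 2-lithioaryl epoxyalkyl ethers. The side of addition follows from the groups beside the triple bond, SiMe3 at C7 and H at C4: the electropositive silicon is a σ-donor that disfavours negative charge on the carbon next to it, so the charge should go to C3a and the oxygen should bond next to silicon (the ortho preference known for N-nucleophiles with 3-silylarynes), a bias that a methoxy group at C7 would reverse and that the weakly electron-withdrawing acetal at C5, para to C7a, reinforces. The dihydrofuran ring closes in the 5-exo-tet mode, preferred on geometric grounds to 6-endo attack at the CH2 terminus. C2 keeps the configuration of 10 because no bond to it is broken, and C3 is set by inversion in the SN2 opening, so the erythro epoxy alcohol maps onto the trans (2R,3S) ring. The step needs proximal regioselectivity, exo ring opening, and ring closure faster than proton capture or Payne migration; these are served by the silyl director, the five-membered transition state, a preformed alkoxide in aprotic THF without free alcohol, and low temperature.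

Step 6
Reactants: 14 [(2R,3S)-2-[4-(benzyloxy)-3-methoxyphenyl]-5-(5,5-dimethyl-1,3-dioxan-2-yl)-7-(trimethylsilyl)-2,3-dihydro-1-benzofuran-3-yl]methanol
Product: 15 [(2R,3S)-2-[4-(benzyloxy)-3-methoxyphenyl]-5-(5,5-dimethyl-1,3-dioxan-2-yl)-7-iodo-2,3-dihydro-1-benzofuran-3-yl]methanol
Conditions: ICl (1.0 equiv), CH2Cl2, −78 to 0 °C; aq. Na2S2O3
Reagents that add atoms: iodine monochloride, ICl
Why: Ipso-iododesilylation: electrophilic attack at the silicon-bearing carbon, activated by the ortho ring oxygen and by β-silyl stabilisation of the arenium ion, should outpace C–H iodination of either ring.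

Step 7
Reactants: 15 [(2R,3S)-2-[4-(benzyloxy)-3-methoxyphenyl]-5-(5,5-dimethyl-1,3-dioxan-2-yl)-7-iodo-2,3-dihydro-1-benzofuran-3-yl]methanol
Product: 16 [(2R,3S)-2-[4-(benzyloxy)-3-methoxyphenyl]-5-(5,5-dimethyl-1,3-dioxan-2-yl)-7-methoxy-2,3-dihydro-1-benzofuran-3-yl]methanol
Conditions: CuI (10 mol %), 3,4,7,8-tetramethyl-1,10-phenanthroline (20 mol %), Cs2CO3, MeOH–toluene, 90 °C
Reagents that add atoms: methanol, CO
Why: Copper-catalysed Ullmann-type C–O coupling of the aryl iodide with methanol should install the C7 methoxy group; solvent methanol outcompetes the primary alcohol, and the acetal, benzyl ether and both stereocentres are inert to carbonate base.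

Step 8
Reactants: 16 [(2R,3S)-2-[4-(benzyloxy)-3-methoxyphenyl]-5-(5,5-dimethyl-1,3-dioxan-2-yl)-7-methoxy-2,3-dihydro-1-benzofuran-3-yl]methanol
Product: 17 [(2R,3S)-2-[4-(benzyloxy)-3-methoxyphenyl]-5-(5,5-dimethyl-1,3-dioxan-2-yl)-7-methoxy-2,3-dihydro-1-benzofuran-3-yl]methyl 3-methylbutanoate
Conditions: 3-methylbutanoyl chloride, Et3N, DMAP (cat.), CH2Cl2, 0 °C to rt
Reagents that add atoms: 3-methylbutanoyl chloride, CC(C)CC(=O)Cl
Why: DMAP-catalysed acylation of the only free hydroxyl group should give the isovalerate ester.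

Step 9
Reactants: 17 [(2R,3S)-2-[4-(benzyloxy)-3-methoxyphenyl]-5-(5,5-dimethyl-1,3-dioxan-2-yl)-7-methoxy-2,3-dihydro-1-benzofuran-3-yl]methyl 3-methylbutanoate
Product: 18 [(2R,3S)-5-(5,5-dimethyl-1,3-dioxan-2-yl)-2-(4-hydroxy-3-methoxyphenyl)-7-methoxy-2,3-dihydro-1-benzofuran-3-yl]methyl 3-methylbutanoate
Conditions: H2 (1 atm), Pd/C (10% Pd), EtOAc, rt
Reagents that add atoms: none
Why: Catalytic hydrogenolysis of the primary benzyl aryl ether should be much faster than cleavage of the hindered cyclic C2–O1 bond, and it is done while the aldehyde is still an acetal and before the alkene is present.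

Step 10
Reactants: 18 [(2R,3S)-5-(5,5-dimethyl-1,3-dioxan-2-yl)-2-(4-hydroxy-3-methoxyphenyl)-7-methoxy-2,3-dihydro-1-benzofuran-3-yl]methyl 3-methylbutanoate
Product: 19 [(2R,3S)-5-formyl-2-(4-hydroxy-3-methoxyphenyl)-7-methoxy-2,3-dihydro-1-benzofuran-3-yl]methyl 3-methylbutanoate
Conditions: aq. HCl (1 M), THF, rt
Reagents that add atoms: water, O
Why: Acid-catalysed acetal hydrolysis should release the aryl aldehyde under conditions that leave the ester and both stereocentres untouched.

Step 11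
Reactants: 19 [(2R,3S)-5-formyl-2-(4-hydroxy-3-methoxyphenyl)-7-methoxy-2,3-dihydro-1-benzofuran-3-yl]methyl 3-methylbutanoate
Product: 20 [(2R,3S)-2-(4-hydroxy-3-methoxyphenyl)-7-methoxy-5-[(E)-3-oxoprop-1-en-1-yl]-2,3-dihydro-1-benzofuran-3-yl]methyl 3-methylbutanoate (CNP0272976.1)
Conditions: Ph3P=CHCHO (1.2 equiv), toluene, 80 °C
Reagents that add atoms: (triphenylphosphoranylidene)acetaldehyde, O=CC=P(c1ccccc1)(c1ccccc1)c1ccccc1
Why: Wittig olefination with the formyl-stabilised ylide should give the (E)-enal directly and tolerates the free phenol and the ester.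

**Compound list**

1 | 3,5-dibromo-4-hydroxybenzaldehyde | O=Cc1cc(Br)c(O)c(Br)c1 | starting material
2 | 2,6-dibromo-4-(5,5-dimethyl-1,3-dioxan-2-yl)phenol | Oc1c(Br)cc(cc1Br)C1OCC(C)(C)CO1 | intermediate
3 | [2,6-dibromo-4-(5,5-dimethyl-1,3-dioxan-2-yl)phenoxy]trimethylsilane | C[Si](C)(C)Oc1c(Br)cc(cc1Br)C1OCC(C)(C)CO1 | intermediate
4 | lithium 2-bromo-4-(5,5-dimethyl-1,3-dioxan-2-yl)-6-(trimethylsilyl)phenolate | [Li+].[O-]c1c(Br)cc(cc1[Si](C)(C)C)C1OCC(C)(C)CO1 | intermediate
5 | [2-bromo-4-(5,5-dimethyl-1,3-dioxan-2-yl)-6-(trimethylsilyl)phenoxy]trimethylsilane | C[Si](C)(C)Oc1c(Br)cc(cc1[Si](C)(C)C)C1OCC(C)(C)CO1 | intermediate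
6 | lithium 4-(5,5-dimethyl-1,3-dioxan-2-yl)-2,6-bis(trimethylsilyl)phenolate | [Li+].[O-]c1c([Si](C)(C)C)cc(cc1[Si](C)(C)C)C1OCC(C)(C)CO1 | intermediate
7 | 4-(5,5-dimethyl-1,3-dioxan-2-yl)-2,6-bis(trimethylsilyl)phenyl trifluoromethanesulfonate | C[Si](C)(C)c1cc(cc([Si](C)(C)C)c1OS(=O)(=O)C(F)(F)F)C1OCC(C)(C)CO1 | intermediate
8 | 4-(benzyloxy)-3-methoxybenzaldehyde | COc1cc(C=O)ccc1OCc1ccccc1 | starting material
9 | rac-1-[4-(benzyloxy)-3-methoxyphenyl]prop-2-en-1-ol | COc1cc(C(O)C=C)ccc1OCc1ccccc1 | intermediate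
10 | (S)-[4-(benzyloxy)-3-methoxyphenyl][(2R)-oxiran-2-yl]methanol | COc1cc([C@H](O)[C@H]2CO2)ccc1OCc1ccccc1 | intermediate
11 | potassium (S)-[4-(benzyloxy)-3-methoxyphenyl][(2R)-oxiran-2-yl]methanolate | [K+].COc1cc([C@H]([O-])[C@H]2CO2)ccc1OCc1ccccc1 | intermediate
12 | 5-(5,5-dimethyl-1,3-dioxan-2-yl)-3-(trimethylsilyl)benzyne (triple bond C1–C2, SiMe3 on C3) | C[Si](C)(C)C1=CC(C2OCC(C)(C)CO2)=CC#C1 | intermediate
13 | potassium 2-{(S)-[4-(benzyloxy)-3-methoxyphenyl][(2R)-oxiran-2-yl]methoxy}-5-(5,5-dimethyl-1,3-dioxan-2-yl)-3-(trimethylsilyl)benzenide (aryl anion ortho to the new ether oxygen) | [K+].COc1cc([C@H](Oc2c([Si](C)(C)C)cc(C3OCC(C)(C)CO3)c[c-]2)[C@H]2CO2)ccc1OCc1ccccc1 | intermediate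
14 | [(2R,3S)-2-[4-(benzyloxy)-3-methoxyphenyl]-5-(5,5-dimethyl-1,3-dioxan-2-yl)-7-(trimethylsilyl)-2,3-dihydro-1-benzofuran-3-yl]methanol | COc1cc([C@@H]2Oc3c([Si](C)(C)C)cc(C4OCC(C)(C)CO4)cc3[C@H]2CO)ccc1OCc1ccccc1 | intermediate
15 | [(2R,3S)-2-[4-(benzyloxy)-3-methoxyphenyl]-5-(5,5-dimethyl-1,3-dioxan-2-yl)-7-iodo-2,3-dihydro-1-benzofuran-3-yl]methanol | COc1cc([C@@H]2Oc3c(I)cc(C4OCC(C)(C)CO4)cc3[C@H]2CO)ccc1OCc1ccccc1 | intermediate
16 | [(2R,3S)-2-[4-(benzyloxy)-3-methoxyphenyl]-5-(5,5-dimethyl-1,3-dioxan-2-yl)-7-methoxy-2,3-dihydro-1-benzofuran-3-yl]methanol | COc1cc([C@@H]2Oc3c(OC)cc(C4OCC(C)(C)CO4)cc3[C@H]2CO)ccc1OCc1ccccc1 | intermediate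
17 | [(2R,3S)-2-[4-(benzyloxy)-3-methoxyphenyl]-5-(5,5-dimethyl-1,3-dioxan-2-yl)-7-methoxy-2,3-dihydro-1-benzofuran-3-yl]methyl 3-methylbutanoate | COc1cc([C@@H]2Oc3c(OC)cc(C4OCC(C)(C)CO4)cc3[C@H]2COC(=O)CC(C)C)ccc1OCc1ccccc1 | intermediate
18 | [(2R,3S)-5-(5,5-dimethyl-1,3-dioxan-2-yl)-2-(4-hydroxy-3-methoxyphenyl)-7-methoxy-2,3-dihydro-1-benzofuran-3-yl]methyl 3-methylbutanoate | COc1cc([C@@H]2Oc3c(OC)cc(C4OCC(C)(C)CO4)cc3[C@H]2COC(=O)CC(C)C)ccc1O | intermediate
19 | [(2R,3S)-5-formyl-2-(4-hydroxy-3-methoxyphenyl)-7-methoxy-2,3-dihydro-1-benzofuran-3-yl]methyl 3-methylbutanoate | COc1cc([C@@H]2Oc3c(OC)cc(C=O)cc3[C@H]2COC(=O)CC(C)C)ccc1O | intermediate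
20 | [(2R,3S)-2-(4-hydroxy-3-methoxyphenyl)-7-methoxy-5-[(E)-3-oxoprop-1-en-1-yl]-2,3-dihydro-1-benzofuran-3-yl]methyl 3-methylbutanoate | COc1cc([C@@H]2Oc3c(OC)cc(/C=C/C=O)cc3[C@H]2COC(=O)CC(C)C)ccc1O | target

**Step count and risks**

Total steps: 11. Longest linear sequence: 9 steps (steps 3–11 from 8; equally steps 1, 2 and 5–11 from 1).

Steps most likely to fail:

Step 5. The alkoxide oxygen may add to the aryne carbon remote from silicon if steric repulsion by SiMe3 outweighs its electronic bias. The epoxy alkoxide may also undergo Payne migration before it is arylated, and the aryl anion may be protonated or may open the epoxide in the 6-endo sense. The fallback fixes the regiochemistry with a leaving group instead of an aryne and uses known chemistry only. It sets out from 10. Commercial 5-bromovanillin is converted into 3-bromo-4-fluoro-5-methoxybenzaldehyde F1 by deoxyfluorination of the phenol (PhenoFluor, CsF, toluene, 110 °C). The sodium alkoxide of 10 (NaH, DMF, 0 °C) then displaces the fluoride para to the formyl group (SNAr, no bond to a stereocentre is touched) to give 3-bromo-4-{(S)-[4-(benzyloxy)-3-methoxyphenyl][(2R)-oxiran-2-yl]methoxy}-5-methoxybenzaldehyde F2. The aldehyde is masked as the acetal 2-[3-bromo-4-{(S)-[4-(benzyloxy)-3-methoxyphenyl][(2R)-oxiran-2-yl]methoxy}-5-methoxyphenyl]-5,5-dimethyl-1,3-dioxane F3 (2,2-dimethylpropane-1,3-diol, PPTS, benzene, reflux). n-BuLi (THF, −78 °C) then effects Br/Li exchange and Parham-type 5-exo opening of the epoxide with inversion. This comes back to the route at 16, so steps 6 and 7 are not needed.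

Step 7. Reductive loss of iodine, or stalling of the copper-mediated C–O bond formation at the position flanked by the ring oxygen, may erode the conversion. The fallback sets out from 15 and replaces the cross-coupling by boron oxidation and O-alkylation. Miyaura borylation (B2pin2, Pd(dppf)Cl2, KOAc, dioxane, 80 °C) should give [(2R,3S)-2-[4-(benzyloxy)-3-methoxyphenyl]-5-(5,5-dimethyl-1,3-dioxan-2-yl)-7-(4,4,5,5-tetramethyl-1,3,2-dioxaborolan-2-yl)-2,3-dihydro-1-benzofuran-3-yl]methanol F4. Oxidation (NaBO3·4H2O, THF–H2O, rt) should give (2R,3S)-2-[4-(benzyloxy)-3-methoxyphenyl]-5-(5,5-dimethyl-1,3-dioxan-2-yl)-3-(hydroxymethyl)-2,3-dihydro-1-benzofuran-7-ol F5. Methylation of the phenol alone (MeI, K2CO3, acetone) comes back to the route at 16.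

Step 4. The rate difference between the two enantiomers of a terminal vinyl carbinol may be too small, which lowers the enantiomeric purity of the epoxy alcohol at useful conversion, and half of the material is lost at best. The fallback sets out from 9 and replaces the resolution by an enantioselective reduction. MnO2 oxidation (CH2Cl2, rt) should give 1-[4-(benzyloxy)-3-methoxyphenyl]prop-2-en-1-one F6. Corey–Bakshi–Shibata reduction ((S)-2-methyl-CBS-oxazaborolidine, catecholborane, toluene, −78 °C) should give (R)-1-[4-(benzyloxy)-3-methoxyphenyl]prop-2-en-1-ol F7. Epoxidation of this single enantiomer in the matched sense (Ti(OiPr)4, L-(+)-diisopropyl tartrate, t-BuOOH, CH2Cl2, −20 °C, full conversion) comes back to the route at 10.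

Further compounds
F1 | step 5 | 3-bromo-4-fluoro-5-methoxybenzaldehyde | COc1cc(C=O)cc(Br)c1F
F2 | step 5 | 3-bromo-4-{(S)-[4-(benzyloxy)-3-methoxyphenyl][(2R)-oxiran-2-yl]methoxy}-5-methoxybenzaldehyde | COc1cc([C@H](Oc2c(Br)cc(C=O)cc2OC)[C@H]2CO2)ccc1OCc1ccccc1
F3 | step 5 | 2-[3-bromo-4-{(S)-[4-(benzyloxy)-3-methoxyphenyl][(2R)-oxiran-2-yl]methoxy}-5-methoxyphenyl]-5,5-dimethyl-1,3-dioxane | COc1cc([C@H](Oc2c(Br)cc(C3OCC(C)(C)CO3)cc2OC)[C@H]2CO2)ccc1OCc1ccccc1
F4 | step 7 | [(2R,3S)-2-[4-(benzyloxy)-3-methoxyphenyl]-5-(5,5-dimethyl-1,3-dioxan-2-yl)-7-(4,4,5,5-tetramethyl-1,3,2-dioxaborolan-2-yl)-2,3-dihydro-1-benzofuran-3-yl]methanol | COc1cc([C@@H]2Oc3c(B4OC(C)(C)C(C)(C)O4)cc(C4OCC(C)(C)CO4)cc3[C@H]2CO)ccc1OCc1ccccc1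
F5 | step 7 | (2R,3S)-2-[4-(benzyloxy)-3-methoxyphenyl]-5-(5,5-dimethyl-1,3-dioxan-2-yl)-3-(hydroxymethyl)-2,3-dihydro-1-benzofuran-7-ol | COc1cc([C@@H]2Oc3c(O)cc(C4OCC(C)(C)CO4)cc3[C@H]2CO)ccc1OCc1ccccc1
F6 | step 4 | 1-[4-(benzyloxy)-3-methoxyphenyl]prop-2-en-1-one | COc1cc(C(=O)C=C)ccc1OCc1ccccc1
F7 | step 4 | (R)-1-[4-(benzyloxy)-3-methoxyphenyl]prop-2-en-1-ol | COc1cc([C@H](O)C=C)ccc1OCc1ccccc1
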